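**Strategy**

- Retrosynthetic cuts: first the C8–O ester bond (E-ferulic acid comes off). Then the C8 carbinol and C7–H go back to a C8 methyl enol ether, and the C4 methyl goes back to a C4 ketone. Last, C5 is taken out of the seven-membered ring (bonds C5–C1 and C5–C6 cut, bond C1–C6 restored), which leaves a benzene ring with a diazoketone side chain, and the aryl–C2 bond is cut (Heck).
- Forward order: the benzene ring is bought with all its substituents. A three-carbon chain is attached and turned into a diazomethyl ketone. Step 8 closes the cyclopentanone and widens the benzene ring to the seven-membered ring in one operation. The ferulate is attached at the end.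
- Enabling feature: the seven-membered ring (C1, C5–C10) bears CH3 on C10, oxygen on C8 and the hydroxyisopropyl group on C7. That is a 4-methoxy-2-methyl-5-(carbinol)phenyl ring into which one carbon, C5, has been inserted between the ipso carbon C1 and the unsubstituted ortho carbon C6. C5 is bonded to C4 of the five-membered ring, where a C=O can stand for CH–CH3.
- Stereochemistry: C5 comes from the chiral copper bis(oxazoline) catalyst. C4 and C7 follow from C5, by hydrogen delivery to the H5 face. C8 follows from C7, by hydride delivery from the C11 alkoxide. The E alkene is bought with ferulic acid.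

Key step: step 8

Numbering: guaiane locants are used (five-membered ring C1–C5; seven-membered ring C1, C5–C10; carbinol carbon C11; C15 is the methyl on C4). In the arene the chain-bearing carbon is C1, followed round the ring by C10 (CH3), C9 (H), C8 (OCH3), C7 (carbinol) and C6 (H).

Assumption: the sense of induction of the copper bis(oxazoline) catalyst with this arene cannot be predicted from a model. Both antipodes of the ligand are commercial, and the route is written for the one that gives (5R)-13.

**Step 1**
Reactants: 1 methyl 2-methoxy-4-methylbenzoate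
Product: 2 methyl 5-bromo-2-methoxy-4-methylbenzoate
Conditions: NBS, MeCN, rt, dark
Reagents that add atoms: N-bromosuccinimide, O=C1CCC(=O)N1Br
Why: Electrophilic aromatic bromination goes para to the methoxy group (the strongest activator), at the carbon that is also ortho to the methyl and meta to the ester, because the other activated position is wedged between methoxy and methyl.

**Step 2**
Reactants: 2 methyl 5-bromo-2-methoxy-4-methylbenzoate
Product: 4 2-(5-bromo-2-methoxy-4-methylphenyl)propan-2-ol, via aryl methyl ketone 3 (not isolated)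
Conditions: MeMgBr (3 equiv), THF, 0 °C to rt; then aq NH4Cl
Reagents that add atoms: methylmagnesium bromide, C[Mg]Br
Why: Double Grignard addition to the ester through the methyl ketone gives the tertiary benzylic carbinol, and the aryl bromide does not exchange with MeMgBr at this temperature.

**Step 3**
Reactants: 4 2-(5-bromo-2-methoxy-4-methylphenyl)propan-2-ol
Product: 5 [2-(5-bromo-2-methoxy-4-methylphenyl)propan-2-yl]oxy(triethyl)silane
Conditions: TESOTf, 2,6-lutidine, CH2Cl2, −78 to 0 °C
Reagents that add atoms: triethylsilyl trifluoromethanesulfonate, CC[Si](CC)(CC)OS(=O)(=O)C(F)(F)F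
Why: A silyl triflate with a hindered pyridine base silylates tertiary alcohols, and the triethylsilyl ether removes the O–H that would quench the mixed anhydride, diazomethane and the carbene, yet it can later be cleaved by fluoride next to a ketone.

**Step 4**
Reactants: 5 [2-(5-bromo-2-methoxy-4-methylphenyl)propan-2-yl]oxy(triethyl)silane; 6 methyl acrylate
Product: 7 methyl (E)-3-{4-methoxy-2-methyl-5-[2-(triethylsilyloxy)propan-2-yl]phenyl}prop-2-enoate
Conditions: Pd(OAc)2 (5 mol %), P(o-tol)3 (10 mol %), Et3N, DMF, 100 °C
Reagents that add atoms: none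
Why: Mizoroki–Heck coupling of an aryl bromide with an acrylate gives the E-cinnamate by syn carbopalladation and syn beta-hydride elimination, and ortho-methyl aryl bromides couple under these phosphine conditions.

**Step 5**
Reactants: 7 methyl (E)-3-{4-methoxy-2-methyl-5-[2-(triethylsilyloxy)propan-2-yl]phenyl}prop-2-enoate
Product: 8 methyl 3-{4-methoxy-2-methyl-5-[2-(triethylsilyloxy)propan-2-yl]phenyl}propanoate
Conditions: H2 (1 atm), 10% Pd/C, EtOAc, rt
Reagents that add atoms: none
Why: Catalytic hydrogenation of a cinnamate C=C is fast at 1 atm, and in neutral ethyl acetate the tertiary benzylic silyl ether and the arene are not attacked.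

**Step 6**
Reactants: 8 methyl 3-{4-methoxy-2-methyl-5-[2-(triethylsilyloxy)propan-2-yl]phenyl}propanoate
Product: 9 3-{4-methoxy-2-methyl-5-[2-(triethylsilyloxy)propan-2-yl]phenyl}propanoic acid
Conditions: LiOH, THF/MeOH/H2O, rt; then 1 M HCl to pH 5, 0 °C
Reagents that add atoms: lithium hydroxide (aqueous), [Li+].[OH-]
Why: Saponification of an unhindered methyl ester; a silyl ether of a tertiary alcohol withstands aqueous hydroxide, and acidification is stopped at pH 5 in the cold so that the benzylic silyl ether does not ionize.

**Step 7**
Reactants: 9 3-{4-methoxy-2-methyl-5-[2-(triethylsilyloxy)propan-2-yl]phenyl}propanoic acid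
Product: 11 1-diazo-4-{4-methoxy-2-methyl-5-[2-(triethylsilyloxy)propan-2-yl]phenyl}butan-2-one, via isobutyl carbonic mixed anhydride 10 (not isolated)
Conditions: isobutyl chloroformate, Et3N, THF, −15 °C; then CH2N2 (excess, Et2O), −15 °C to rt
Reagents that add atoms: isobutyl chloroformate, CC(C)COC(=O)Cl (its atoms stay only in 10); diazomethane, C=[N+]=[N-]
Why: Acylation of diazomethane by a mixed carbonic anhydride (first stage of an Arndt–Eistert sequence) gives the terminal diazoketone without the HCl that an acid chloride route would release onto the acid-labile benzylic silyl ether.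

**Step 8**
Reactants: 11 1-diazo-4-{4-methoxy-2-methyl-5-[2-(triethylsilyloxy)propan-2-yl]phenyl}butan-2-one
Product: 13 (5R)-8-methoxy-11-(triethylsilyloxy)-15-norguaia-1(10),6,8-trien-4-one [(8aR)-6-methoxy-4-methyl-7-[2-(triethylsilyloxy)propan-2-yl]-3,8a-dihydroazulen-1(2H)-one], via norcaradiene 12 (not isolated)
Conditions: [Cu(MeCN)4]PF6 (5 mol %), 2,2'-(propane-2,2-diyl)bis(4-phenyl-4,5-dihydrooxazole) (Ph-box, one antipode, 6 mol %), Na[B(3,5-(CF3)2C6H3)4] (6 mol %), CH2Cl2, 40 °C, slow addition of 11; filtration through neutral Al2O3, used at once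
Reagents that add atoms: none
Why: The copper carbene formed from 11 by loss of N2 adds as an electrophile across the C1–C6 π bond of the anisole ring to give norcaradiene 12, whose disrotatory six-electron electrocyclic opening breaks the old C1–C6 bond and gives the cycloheptatriene 13 as its 8a-H (3,8a-dihydro) isomer; this is the intramolecular Büchner reaction of 1-diazo-4-arylbutan-2-ones, known with dirhodium carboxylates and, in enantioselective form, with copper bis(oxazoline) catalysts. The cyclopentanone closes by a (2+1) cycloaddition in which the three-atom tether (C2, C3, C4) holds the carbene carbon C5 over the ipso carbon (a 5-exo-type closure onto the arene), and the seven-membered ring arises by one-carbon expansion of the benzene ring when the cyclopropane bond C1–C6 opens, not by a cyclization. The one stereocentre that remains, C5, is decided by which face of the flat arene the carbene reaches, and the C2-symmetric bis(oxazoline) on copper selects that face. The step needs attack on the C1–C6 bond and not on C1–C10: the methyl group on C10 hinders that bond and would have to end on a fully substituted cyclopropane carbon, whereas C6 carries only hydrogen. It also needs cyclopropanation rather than O–H insertion or aromatic substitution: the para-methoxy group makes the ring electron-rich for the electrophilic carbene, the carbinol is capped as its silyl ether and the non-coordinating borate counterion keeps the copper centre reactive. Because H5 of 13 is alpha to the ketone and doubly allylic, 13 is kept away from acid and base and methylenated immediately.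

**Step 9**
Reactants: 13 (5R)-8-methoxy-11-(triethylsilyloxy)-15-norguaia-1(10),6,8-trien-4-one
Product: 14 (5S)-8-methoxy-11-(triethylsilyloxy)guaia-1(10),4(15),6,8-tetraene (C4 exocyclic methylene)
Conditions: Tebbe reagent Cp2Ti(μ-CH2)(μ-Cl)AlMe2, pyridine (cat.), THF/toluene, −40 to 0 °C; dilute aq NaOH quench, basic Al2O3
Reagents that add atoms: Tebbe reagent, C[Al-]1(C)C[Ti]([Cl+]1)(C2C=CC=C2)C3C=CC=C3
Why: Tebbe methylenation runs through a titanium methylidene and an oxatitanacyclobutane, is not basic, and therefore converts easily enolized ketones into 1,1-disubstituted alkenes without touching H5, while enol and silyl ethers are inert to it.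

**Step 10**
Reactants: 14 (5S)-8-methoxy-11-(triethylsilyloxy)guaia-1(10),4(15),6,8-tetraene
Product: 15 (4S,5R)-8-methoxy-11-(triethylsilyloxy)guaia-1(10),6,8-triene
Conditions: H2 (1 atm), RhCl(PPh3)3 (5 mol %), benzene, rt
Reagents that add atoms: none
Why: Homogeneous hydrogenation with Wilkinson's catalyst reduces 1,1-disubstituted alkenes much faster than tri- and tetrasubstituted ones, so only the exocyclic methylene should react, and H2 should add to the face of the five-membered ring that carries H5, since the other face is covered by C6 and the folded seven-membered ring, which sets C4 (S) with the methyl group cis to C6.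

**Step 11**
Reactants: 15 (4S,5R)-8-methoxy-11-(triethylsilyloxy)guaia-1(10),6,8-triene
Product: 16 (4S,5R)-11-(triethylsilyloxy)guaia-1(10),6-dien-8-one
Conditions: oxalic acid (cat.), THF/H2O, 0 °C
Reagents that add atoms: water, O
Why: Mild acid hydrolysis of a methyl enol ether, in which kinetic protonation at C9 (the carbon next to the oxygen-bearing carbon, as in the oxalic acid hydrolysis of dienol ethers to beta,gamma-unsaturated ketones) gives an oxocarbenium ion that is also allylic to C6=C7, so that the C8 ketone appears conjugated to C6=C7 while the C1=C10 alkene stays in place and no stereocentre is touched.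

**Step 12**
Reactants: 16 (4S,5R)-11-(triethylsilyloxy)guaia-1(10),6-dien-8-one
Product: 17 (4S,5S,7R)-11-(triethylsilyloxy)guai-1(10)-en-8-one
Conditions: Stryker's reagent [(Ph3P)CuH]6 (0.4 equiv), H2O (3 equiv), degassed benzene, rt
Reagents that add atoms: none
Why: Conjugate reduction with a phosphine copper hydride (hydride to C6, then protonation of the copper enolate at C7 by water) leaves the isolated tetrasubstituted alkene alone, and the proton should enter C7 from the H5 face, which places the bulky C11 group 1,3-cis to the C5–C4 bond where both can be pseudo-equatorial, so that kinetic and thermodynamic preference should agree (C7 R in the ketone).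

**Step 13**
Reactants: 17 (4S,5S,7R)-11-(triethylsilyloxy)guai-1(10)-en-8-one
Product: 18 (4S,5S,7R)-11-hydroxyguai-1(10)-en-8-one
Conditions: HF·pyridine, pyridine, THF, 0 °C to rt
Reagents that add atoms: none
Why: Cleavage of the triethylsilyl ether by pyridine-buffered HF avoids the basic conditions under which a beta-hydroxy ketone would undergo retro-aldol cleavage, dehydration, epimerization at C7 or migration of the C1=C10 alkene.

**Step 14**
Reactants: 18 (4S,5S,7R)-11-hydroxyguai-1(10)-en-8-one
Product: 19 (4S,5S,7S,8S)-guai-1(10)-ene-8,11-diol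
Conditions: Me4NBH(OAc)3 (5 equiv), MeCN/AcOH 1:1, −20 °C; aq potassium sodium tartrate
Reagents that add atoms: none
Why: Hydroxyl-directed reduction (Evans–Saksena), in which the C11 hydroxyl replaces an acetate on boron and the bound borohydride delivers hydride intramolecularly to the carbonyl face on which C11 lies, so that the new C8 hydroxyl ends trans to the hydroxyisopropyl group (C8 S), while the weakly acidic medium does not epimerize C7.

**Step 15**
Reactants: 20 trans-ferulic acid
Product: 22 (E)-4-O-(tert-butyldimethylsilyl)ferulic acid, via bis-silylated ferulate 21 (not isolated)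
Conditions: TBSCl (2.4 equiv), imidazole, DMF, rt; then AcOH/THF/H2O, rt
Reagents that add atoms: tert-butyldimethylsilyl chloride, CC(C)(C)[Si](C)(C)Cl
Why: Silyl chloride and imidazole silylate both the phenol and the acid, and the silyl ester is hydrolysed in dilute acetic acid far faster than the aryl silyl ether, with the E alkene untouched.

**Step 16**
Reactants: 19 (4S,5S,7S,8S)-guai-1(10)-ene-8,11-diol; 22 (E)-4-O-(tert-butyldimethylsilyl)ferulic acid
Product: 24 (4S,5S,7S,8S)-11-hydroxyguai-1(10)-en-8-yl (E)-4-O-(tert-butyldimethylsilyl)ferulate, via Yamaguchi mixed anhydride 23 (not isolated)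
Conditions: 2,4,6-Cl3C6H2COCl, Et3N, THF, rt; then 19, DMAP, toluene, rt to 40 °C
Reagents that add atoms: 2,4,6-trichlorobenzoyl chloride, O=C(Cl)c1c(Cl)cc(Cl)cc1Cl (its atoms stay only in 23)
Why: Yamaguchi esterification, in which DMAP attacks the cinnamoyl carbonyl of the mixed anhydride (the trichlorobenzoyl carbonyl is shielded) and the acylpyridinium acylates the secondary C8 hydroxyl with retention, while the tertiary C11 hydroxyl is too hindered to react.

**Step 17**
Reactants: 24 (4S,5S,7S,8S)-11-hydroxyguai-1(10)-en-8-yl (E)-4-O-(tert-butyldimethylsilyl)ferulate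
Product: 25 (4S,5S,7S,8S)-11-hydroxyguai-1(10)-en-8-yl (E)-ferulate (CNP0241038.1)
Conditions: TBAF, AcOH (1:1), THF, 0 °C
Reagents that add atoms: none
Why: An aryl silyl ether is cleaved by fluoride faster than anything else in the molecule, and buffering with acetic acid keeps the phenoxide from cleaving or transferring the ferulate ester.

**Compound list**

1 | methyl 2-methoxy-4-methylbenzoate | COC(=O)c1ccc(C)cc1OC | starting material
2 | methyl 5-bromo-2-methoxy-4-methylbenzoate | COC(=O)c1cc(Br)c(C)cc1OC | intermediate
3 | 1-(5-bromo-2-methoxy-4-methylphenyl)ethan-1-one (formed in the flask, not isolated) | CC(=O)c1cc(Br)c(C)cc1OC | intermediate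
4 | 2-(5-bromo-2-methoxy-4-methylphenyl)propan-2-ol | CC(C)(O)c1cc(Br)c(C)cc1OC | intermediate
5 | [2-(5-bromo-2-methoxy-4-methylphenyl)propan-2-yl]oxy(triethyl)silane | CC[Si](CC)(CC)OC(C)(C)c1cc(Br)c(C)cc1OC | intermediate
6 | methyl acrylate | C=CC(=O)OC | starting material
7 | methyl (E)-3-{4-methoxy-2-methyl-5-[2-(triethylsilyloxy)propan-2-yl]phenyl}prop-2-enoate | COC(=O)/C=C/c1cc(C(C)(C)O[Si](CC)(CC)CC)c(OC)cc1C | intermediate
8 | methyl 3-{4-methoxy-2-methyl-5-[2-(triethylsilyloxy)propan-2-yl]phenyl}propanoate | COC(=O)CCc1cc(C(C)(C)O[Si](CC)(CC)CC)c(OC)cc1C | intermediate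
9 | 3-{4-methoxy-2-methyl-5-[2-(triethylsilyloxy)propan-2-yl]phenyl}propanoic acid | OC(=O)CCc1cc(C(C)(C)O[Si](CC)(CC)CC)c(OC)cc1C | intermediate
10 | isobutyl carbonic mixed anhydride of acid 9 (formed in the flask, not isolated) | CC(C)COC(=O)OC(=O)CCc1cc(C(C)(C)O[Si](CC)(CC)CC)c(OC)cc1C | intermediate
11 | 1-diazo-4-{4-methoxy-2-methyl-5-[2-(triethylsilyloxy)propan-2-yl]phenyl}butan-2-one | [N-]=[N+]=CC(=O)CCc1cc(C(C)(C)O[Si](CC)(CC)CC)c(OC)cc1C | intermediate
12 | norcaradiene: cyclopropane C1–C5–C6 cis-fused to the cyclopentanone and to the 8-methoxy-10-methyl-7-(silyloxyalkyl)cyclohexa-7,9-diene, H5 on the diene side (formed in the flask, not isolated) | O=C1CC[C@]23[C@H]1[C@H]2C(C(C)(C)O[Si](CC)(CC)CC)=C(OC)C=C3C | intermediate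
13 | (5R)-8-methoxy-11-(triethylsilyloxy)-15-norguaia-1(10),6,8-trien-4-one; (8aR)-6-methoxy-4-methyl-7-[2-(triethylsilyloxy)propan-2-yl]-3,8a-dihydroazulen-1(2H)-one | O=C1CCC2=C(C)C=C(OC)C(C(C)(C)O[Si](CC)(CC)CC)=C[C@@H]12 | intermediate
14 | (5S)-8-methoxy-11-(triethylsilyloxy)guaia-1(10),4(15),6,8-tetraene | C=C1CCC2=C(C)C=C(OC)C(C(C)(C)O[Si](CC)(CC)CC)=C[C@@H]12 | intermediate
15 | (4S,5R)-8-methoxy-11-(triethylsilyloxy)guaia-1(10),6,8-triene | COC1=CC(C)=C2CC[C@H](C)[C@@H]2C=C1C(C)(C)O[Si](CC)(CC)CC | intermediate
16 | (4S,5R)-11-(triethylsilyloxy)guaia-1(10),6-dien-8-one | O=C1CC(C)=C2CC[C@H](C)[C@@H]2C=C1C(C)(C)O[Si](CC)(CC)CC | intermediate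
17 | (4S,5S,7R)-11-(triethylsilyloxy)guai-1(10)-en-8-one | O=C1CC(C)=C2CC[C@H](C)[C@@H]2C[C@@H]1C(C)(C)O[Si](CC)(CC)CC | intermediate
18 | (4S,5S,7R)-11-hydroxyguai-1(10)-en-8-one | O=C1CC(C)=C2CC[C@H](C)[C@@H]2C[C@@H]1C(C)(C)O | intermediate
19 | (4S,5S,7S,8S)-guai-1(10)-ene-8,11-diol (H4, H5 and H7 cis; 8-OH on the same face as these hydrogens and trans to the hydroxyisopropyl group) | O[C@H]1CC(C)=C2CC[C@H](C)[C@@H]2C[C@@H]1C(C)(C)O | intermediate
20 | trans-ferulic acid | COc1cc(/C=C/C(=O)O)ccc1O | starting material
21 | tert-butyldimethylsilyl (E)-4-O-(tert-butyldimethylsilyl)ferulate (formed in the flask, not isolated) | COc1cc(/C=C/C(=O)O[Si](C)(C)C(C)(C)C)ccc1O[Si](C)(C)C(C)(C)C | intermediate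
22 | (E)-4-O-(tert-butyldimethylsilyl)ferulic acid | COc1cc(/C=C/C(=O)O)ccc1O[Si](C)(C)C(C)(C)C | intermediate
23 | mixed anhydride of 22 and 2,4,6-trichlorobenzoic acid (formed in the flask, not isolated) | COc1cc(/C=C/C(=O)OC(=O)c2c(Cl)cc(Cl)cc2Cl)ccc1O[Si](C)(C)C(C)(C)C | intermediate
24 | (4S,5S,7S,8S)-11-hydroxyguai-1(10)-en-8-yl (E)-4-O-(tert-butyldimethylsilyl)ferulate | COc1cc(/C=C/C(=O)O[C@H]2CC(C)=C3CC[C@H](C)[C@@H]3C[C@@H]2C(C)(C)O)ccc1O[Si](C)(C)C(C)(C)C | intermediate
25 | (4S,5S,7S,8S)-11-hydroxyguai-1(10)-en-8-yl (E)-ferulate, CNP0241038.1 | COc1cc(/C=C/C(=O)O[C@H]2CC(C)=C3CC[C@H](C)[C@@H]3C[C@@H]2C(C)(C)O)ccc1O | target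

**Step count**

Total: 17 steps. Longest linear sequence: 16 steps (1 to 25 through steps 1–14, 16 and 17); step 15 prepares the acid partner.

**Steps most likely to fail**

Step 8. The chiral catalyst may discriminate poorly between the two faces of this tetrasubstituted arene, so that C5 is formed with low enantiomeric purity. The fallback replaces catalyst control by reagent control at the neighbouring carbonyl followed by a separation. It sets out from diazoketone 11, which is cyclized with achiral Rh2(OAc)4 in CH2Cl2 to the racemic trienone F1. Reduction with catecholborane and the (S)-methyl oxazaborolidine (Corey–Bakshi–Shibata), which treats C5 as the large and C3 as the small substituent, should deliver hydride to the same carbonyl face of both enantiomers. This gives two diastereomeric carbinols, the (4R,5R)-carbinol F2 and the (4R,5S)-carbinol F3, which are separated by chromatography. Oxidation of F2 with Dess–Martin periodinane buffered with NaHCO3 returns to the route at 13.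

Step 10. The rhodium catalyst may reduce or isomerize part of the conjugated triene, or be held back by diene binding, so that the exocyclic methylene is not hydrogenated cleanly. The fallback moves the hydrogenation to a stage where only the tetrasubstituted C1=C10 alkene competes. It sets out from tetraene 14, which is hydrolysed with oxalic acid in wet THF to the methylene dienone F4. Conjugate reduction with [(Ph3P)CuH]6 and water gives the methylene ketone F5. Hydrogenation of F5 with RhCl(PPh3)3 from the H5 face returns to the route at 17.

Step 12. The copper enolate may be protonated with poor facial selectivity at C7, or the hindered enone may undergo carbonyl reduction instead. The fallback sets C8 first by reagent control and then C7 by a hydroxyl-directed hydrogenation. It sets out from enone 16, which is reduced at the carbonyl with catecholborane and the (R)-methyl oxazaborolidine (alkenyl side as the large group) to the (8S)-allylic alcohol F6. Hydrogenation with the cationic complex [Rh(nbd)(dppb)]BF4 delivers H2 to C6=C7 from the face of the C8 hydroxyl and gives the saturated 11-silyl ether F7, with H7 cis to the C8 oxygen. HF·pyridine then removes the silyl group and the sequence returns to the route at 19, so that steps 13 and 14 are not needed.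

**Further compounds**

F1 | step 8 | racemic 8-methoxy-11-(triethylsilyloxy)-15-norguaia-1(10),6,8-trien-4-one | O=C1CCC2=C(C)C=C(OC)C(C(C)(C)O[Si](CC)(CC)CC)=CC12
F2 | step 8 | (4R,5R)-8-methoxy-11-(triethylsilyloxy)-15-norguaia-1(10),6,8-trien-4-ol | O[C@@H]1CCC2=C(C)C=C(OC)C(C(C)(C)O[Si](CC)(CC)CC)=C[C@@H]12
F3 | step 8 | (4R,5S)-8-methoxy-11-(triethylsilyloxy)-15-norguaia-1(10),6,8-trien-4-ol | O[C@@H]1CCC2=C(C)C=C(OC)C(C(C)(C)O[Si](CC)(CC)CC)=C[C@H]12
F4 | step 10 | (5S)-11-(triethylsilyloxy)guaia-1(10),4(15),6-trien-8-one | C=C1CCC2=C(C)CC(=O)C(C(C)(C)O[Si](CC)(CC)CC)=C[C@@H]12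
F5 | step 10 | (5S,7R)-11-(triethylsilyloxy)guaia-1(10),4(15)-dien-8-one | C=C1CCC2=C(C)CC(=O)[C@@H](C(C)(C)O[Si](CC)(CC)CC)C[C@@H]12
F6 | step 12 | (4S,5R,8S)-11-(triethylsilyloxy)guaia-1(10),6-dien-8-ol | O[C@H]1CC(C)=C2CC[C@H](C)[C@@H]2C=C1C(C)(C)O[Si](CC)(CC)CC
F7 | step 12 | (4S,5S,7S,8S)-11-(triethylsilyloxy)guai-1(10)-en-8-ol | O[C@H]1CC(C)=C2CC[C@H](C)[C@@H]2C[C@@H]1C(C)(C)O[Si](CC)(CC)CC
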